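**Retrosynthetic overview**
1. Target 10 ⇒ aldehyde 6 + styryl diazomethyl ketone 9. The 1,3-diketone is closed by Sn(II)-mediated aldehyde–diazoketone homologation with loss of N2.
2. 6 ⇒ coniferaldehyde 3 + diene 2. The key event is C=N bond formation between 3 and a chiral pyrrolidine; the resulting iminium ion undergoes an exo-selective [4+2] that builds the cyclohexene and all three stereocentres, and hydrolysis returns the amine.
3. 9 ⇒ dehydrozingerone 7 by diazo (C=N2) transfer; 2 ⇒ 3,4-dimethoxycinnamaldehyde 1 by Wittig methylenation.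
4. Ring order: the three arenes are bought; the cyclohexene is the only ring formed (step 2).

Assumption: keto–enol tautomers of the 1,3-diketone are treated as one compound (the target is drawn as the enol conjugated to the styryl group).

**Route**

Step 1
Reactants: 1 (E)-3-(3,4-dimethoxyphenyl)prop-2-enal
Product: 2 (E)-1-(3,4-dimethoxyphenyl)buta-1,3-diene
Conditions: Ph3PCH3Br (1.3 equiv), KOtBu (1.25 equiv), THF, 0 °C; then 1, 0 °C → rt
Reagents that add atoms: methyltriphenylphosphonium bromide, C[P+](c1ccccc1)(c1ccccc1)c1ccccc1.[Br-]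
Why: Wittig methylenation of the enal carbonyl; the existing E-alkene is not touched, so the diene is obtained as the pure E isomer and no stereocentre is formed.

Step 2
Reactants: 3 (E)-3-(4-hydroxy-3-methoxyphenyl)prop-2-enal (coniferaldehyde); 2 (E)-1-(3,4-dimethoxyphenyl)buta-1,3-diene (1.5 equiv)
Product: 6 (1R,2R,6S)-2-(3,4-dimethoxyphenyl)-6-(4-hydroxy-3-methoxyphenyl)cyclohex-3-ene-1-carbaldehyde, via dienophile iminium ion 4 (not isolated), via cycloadduct iminium ion 5 (not isolated)
Conditions: (S)-2-{bis[3,5-bis(trifluoromethyl)phenyl][(triethylsilyl)oxy]methyl}pyrrolidine (20 mol%), CF3CO2H (20 mol%), toluene, 4 °C → rt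
Reagents that add atoms: none
Why: Proposed new method: amine-catalysed exo-selective Diels–Alder reaction in which condensation of the chiral pyrrolidine with 3 (C=N bond formation) gives the E,s-trans iminium ion 4, whose lowered LUMO accepts the electron-rich diene; the C(Ar)2OSiEt3 group covers the Re face of C-β, so the CH2 terminus of 2 (largest HOMO coefficient) bonds to the Si face and sets the guaiacyl-bearing centre as S; the aryl-bearing diene terminus bonds to C-α on the same face, which puts the formyl carbon trans to the guaiacyl group (from the E enal); the exo arrangement, in which the bulky pyrrolidinium is turned away from the diene and so avoids its outside aryl group, puts CHO trans to the dimethoxyphenyl group as well; hydrolysis of 5 releases 6 and the amine, and because all-trans (all-equatorial) C-1 is also the thermodynamic epimer, enamine-mediated epimerisation cannot erode it; closest known reaction: diarylprolinol silyl ether/acid-catalysed exo-selective iminium Diels–Alder of cinnamaldehyde with cyclopentadiene and simple alkyl dienes, not shown for open-chain 1-aryl dienes or free-phenol enals.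

Step 3
Reactants: 7 (E)-4-(4-hydroxy-3-methoxyphenyl)but-3-en-2-one (dehydrozingerone)
Product: 9 (E)-1-diazo-4-(4-hydroxy-3-methoxyphenyl)but-3-en-2-one, via trifluoroacetyl diketone 8 (not isolated)
Conditions: LiHMDS (2.2 equiv), THF, −78 °C; CF3CO2CH2CF3 (1.3 equiv), −78 °C; aq. HCl work-up; crude + MsN3 (1.5 equiv), Et3N (1.5 equiv), H2O (1 equiv), MeCN, rt
Reagents that add atoms: methanesulfonyl azide, CS(=O)(=O)N=[N+]=[N-]
Why: Danheiser detrifluoroacetylative diazo transfer: the phenoxide/enolate dianion is C-trifluoroacetylated at the only enolisable carbon, and the activated 1,3-diketone 8 takes N2 from MsN3 with loss of the trifluoroacetyl group; no stereocentre is formed and the E-alkene is untouched.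

Step 4
Reactants: 6 (1R,2R,6S)-2-(3,4-dimethoxyphenyl)-6-(4-hydroxy-3-methoxyphenyl)cyclohex-3-ene-1-carbaldehyde; 9 (E)-1-diazo-4-(4-hydroxy-3-methoxyphenyl)but-3-en-2-one (1.3 equiv, added slowly)
Product: 10 (2Z,4E)-1-[(1R,2R,6S)-2-(3,4-dimethoxyphenyl)-6-(4-hydroxy-3-methoxyphenyl)cyclohex-3-en-1-yl]-3-hydroxy-5-(4-hydroxy-3-methoxyphenyl)penta-2,4-dien-1-one
Conditions: SnCl2 (0.2 equiv), CH2Cl2, rt
Reagents that add atoms: none
Why: Roskamp-type homologation in its α-diazo ketone (Padwa) variant: the Sn(II)-activated aldehyde is attacked by the diazo carbon, and a 1,2-hydride shift with loss of N2 gives the 1,3-diketone, which enolises to the conjugated keto-enol; no new stereocentre is formed and C-1, now α to the ketone, already has its thermodynamically favoured all-trans configuration.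

**Compound list**
1 | (E)-3-(3,4-dimethoxyphenyl)prop-2-enal (3,4-dimethoxycinnamaldehyde) | COc1ccc(/C=C/C=O)cc1OC | starting material
2 | (E)-1-(3,4-dimethoxyphenyl)buta-1,3-diene | COc1ccc(/C=C/C=C)cc1OC | intermediate
3 | (E)-3-(4-hydroxy-3-methoxyphenyl)prop-2-enal (coniferaldehyde) | COc1cc(/C=C/C=O)ccc1O | starting material
4 | E-iminium trifluoroacetate of 3 with the (S)-pyrrolidine catalyst: (S)-2-{bis[3,5-bis(trifluoromethyl)phenyl][(triethylsilyl)oxy]methyl}-1-[(E)-3-(4-hydroxy-3-methoxyphenyl)allylidene]pyrrolidin-1-ium trifluoroacetate | COc1cc(/C=C/C=[N+]2/[C@H](C(O[Si](CC)(CC)CC)(c3cc(C(F)(F)F)cc(C(F)(F)F)c3)c3cc(C(F)(F)F)cc(C(F)(F)F)c3)CCC2)ccc1O.[O-]C(=O)C(F)(F)F | intermediate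
5 | iminium trifluoroacetate of aldehyde 6 with the (S)-pyrrolidine catalyst (ring centres as in 6; C=N geometry not defined) | C(=[N+]2CCC[C@H]2C(O[Si](CC)(CC)CC)(c2cc(C(F)(F)F)cc(C(F)(F)F)c2)c2cc(C(F)(F)F)cc(C(F)(F)F)c2)[C@@H]1[C@@H](c2ccc(O)c(OC)c2)CC=C[C@H]1c1ccc(OC)c(OC)c1.[O-]C(=O)C(F)(F)F | intermediate
6 | (1R,2R,6S)-2-(3,4-dimethoxyphenyl)-6-(4-hydroxy-3-methoxyphenyl)cyclohex-3-ene-1-carbaldehyde (CHO trans to both aryl groups, aryl groups cis to each other) | O=C[C@@H]1[C@@H](c2ccc(O)c(OC)c2)CC=C[C@H]1c1ccc(OC)c(OC)c1 | intermediate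
7 | (E)-4-(4-hydroxy-3-methoxyphenyl)but-3-en-2-one (dehydrozingerone) | COc1cc(/C=C/C(C)=O)ccc1O | starting material
8 | (E)-1,1,1-trifluoro-6-(4-hydroxy-3-methoxyphenyl)hex-5-ene-2,4-dione | COc1cc(/C=C/C(=O)CC(=O)C(F)(F)F)ccc1O | intermediate
9 | (E)-1-diazo-4-(4-hydroxy-3-methoxyphenyl)but-3-en-2-one | COc1cc(/C=C/C(=O)C=[N+]=[N-])ccc1O | intermediate
10 | (2Z,4E)-1-[(1R,2R,6S)-2-(3,4-dimethoxyphenyl)-6-(4-hydroxy-3-methoxyphenyl)cyclohex-3-en-1-yl]-3-hydroxy-5-(4-hydroxy-3-methoxyphenyl)penta-2,4-dien-1-one | COc1cc(/C=C/C(O)=C/C(=O)[C@@H]2[C@@H](c3ccc(O)c(OC)c3)CC=C[C@H]2c2ccc(OC)c(OC)c2)ccc1O | target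

**Step count and risks**
Total steps: 4. Longest linear sequence: 3 steps (1 → 2 → 6 → 10).

Step 2, the proposed new method, is the most likely to fail. The free para-hydroxyl makes the iminium ion less electrophilic, the diene is acid-sensitive, and exo control with an open-chain 1-aryl diene is untested. The fallback uses known chemistry and sets out from 3 and 2: uncatalysed thermal Diels–Alder reaction in xylene at 140 °C with BHT in a sealed tube. It gives the all-trans aldehyde as a racemate, that is 6 together with its enantiomer (1S,2S,6R)-2-(3,4-dimethoxyphenyl)-6-(4-hydroxy-3-methoxyphenyl)cyclohex-3-ene-1-carbaldehyde F1, plus the racemic endo diastereomer F2, in which CHO is cis to the dimethoxyphenyl group. F2 is removed by silica chromatography, 6 is separated from F1 by preparative chiral SFC, and the route is rejoined at 6.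

Step 4 is the second risk: the formyl group of 6 is flanked by two aryl-bearing carbons, so the Sn(II)-mediated addition of the diazoketone may be slow. The fallback changes the C–C bond construction to aldol addition followed by oxidation and sets out from 6 and 7. TBSCl/imidazole converts 6 into its O-TBS ether F6 and 7 into O-TBS dehydrozingerone F3. The lithium enolate of F3, made with LDA in THF at −78 °C, adds to F6 to give the β-hydroxy ketone F7 as both carbinol epimers. Dess–Martin periodinane oxidises F7 to the bis-TBS ether F8 of the target, and HF·pyridine removes both silyl groups from F8, so the route is rejoined at 10.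

Step 3 is the third risk: the lithium phenoxide may make enolisation of the methyl ketone incomplete or be acylated itself. The fallback changes to a protecting-group strategy and sets out from 7. TBSCl/imidazole gives O-TBS dehydrozingerone F3. Enolisation of F3 with LiHMDS (1.1 equiv) and trifluoroacetylation give the O-TBS trifluoroacetyl diketone F4, and MsN3/Et3N converts F4 into the O-TBS diazoketone F5. TBAF/AcOH then removes the silyl group from F5 and the route is rejoined at 9.

**Further compounds**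
F1 | step 2 | (1S,2S,6R)-2-(3,4-dimethoxyphenyl)-6-(4-hydroxy-3-methoxyphenyl)cyclohex-3-ene-1-carbaldehyde (enantiomer of 6) | O=C[C@H]1[C@H](c2ccc(O)c(OC)c2)CC=C[C@@H]1c1ccc(OC)c(OC)c1
F2 | step 2 | racemic endo diastereomer of 6, CHO cis to the dimethoxyphenyl group; (1R,2S,6S) enantiomer drawn | O=C[C@@H]1[C@@H](c2ccc(O)c(OC)c2)CC=C[C@@H]1c1ccc(OC)c(OC)c1
F3 | step 3 | (E)-4-[4-(tert-butyldimethylsilyloxy)-3-methoxyphenyl]but-3-en-2-one | COc1cc(/C=C/C(C)=O)ccc1O[Si](C)(C)C(C)(C)C
F4 | step 3 | (E)-6-[4-(tert-butyldimethylsilyloxy)-3-methoxyphenyl]-1,1,1-trifluorohex-5-ene-2,4-dione | COc1cc(/C=C/C(=O)CC(=O)C(F)(F)F)ccc1O[Si](C)(C)C(C)(C)C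
F5 | step 3 | (E)-4-[4-(tert-butyldimethylsilyloxy)-3-methoxyphenyl]-1-diazobut-3-en-2-one | COc1cc(/C=C/C(=O)C=[N+]=[N-])ccc1O[Si](C)(C)C(C)(C)C
F6 | step 4 | (1R,2R,6S)-6-[4-(tert-butyldimethylsilyloxy)-3-methoxyphenyl]-2-(3,4-dimethoxyphenyl)cyclohex-3-ene-1-carbaldehyde | O=C[C@@H]1[C@@H](c2ccc(O[Si](C)(C)C(C)(C)C)c(OC)c2)CC=C[C@H]1c1ccc(OC)c(OC)c1
F7 | step 4 | (E)-1-[4-(tert-butyldimethylsilyloxy)-3-methoxyphenyl]-5-{(1R,2R,6S)-6-[4-(tert-butyldimethylsilyloxy)-3-methoxyphenyl]-2-(3,4-dimethoxyphenyl)cyclohex-3-en-1-yl}-5-hydroxypent-1-en-3-one (both C-5 epimers) | COc1cc(/C=C/C(=O)CC(O)[C@@H]2[C@@H](c3ccc(O[Si](C)(C)C(C)(C)C)c(OC)c3)CC=C[C@H]2c2ccc(OC)c(OC)c2)ccc1O[Si](C)(C)C(C)(C)C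
F8 | step 4 | bis(tert-butyldimethylsilyl) ether of 10 at both phenols | COc1cc(/C=C/C(O)=C/C(=O)[C@@H]2[C@@H](c3ccc(O[Si](C)(C)C(C)(C)C)c(OC)c3)CC=C[C@H]2c2ccc(OC)c(OC)c2)ccc1O[Si](C)(C)C(C)(C)C
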